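**Plan**

1. Cuts: C6–C7 (decarboxylative alkenylation of a C6 radical by a C7 enol triflate), C4–C5 (doubly decarboxylative coupling), C7–C8 (formylation of the ring ketone) and C12–C13 (allylbarium addition); the acetates and the C10 chlorine are functional-group operations.
2. Enabling feature: C6 is the oxygen-bearing sp3 carbon of the C5/C6 threo diol, so it can sit in a trans-1,3-dioxolane as a carboxyl-derived flat radical that bonds anti to the C5 chain; C7 is the β-carbon of the exocyclic enone C7=C8–C9=O on the cyclopentenone ring, i.e. the formyl carbon of a 2-formyl ketone whose lithium chelate gives a Z enol triflate.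
3. Fragment A (steps 1–7): dibenzyl L-tartrate → acetonide → half ester → redox-active ester → C4–C5 coupling with a glutarate-derived radical → second redox-active ester 11; the dioxolane is a temporary ring, opened in step 18.
4. Fragment B (steps 8–16): the cyclopentene ring is bought as silyloxycyclopentenone 14; Z-octenylbarium addition, desilylation/oxidation, epoxidation/HCl (C10–Cl), silylation, formylation and Z-selective triflation give 26.
5. Union in step 17, then acetonide cleavage without protic acid, diacetylation and removal of the C12 silyl group (steps 18–20).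
6. Stereochemistry: C5 and C6 from L-tartaric acid (each radical coupling anti on the dioxolane); C12 by 1,2-addition anti to the silyloxy group of 14, whose carbinol carbon is then oxidised to the C9 ketone; 14Z from (Z)-oct-2-en-1-ol; 7Z from the chelated enolate and its retention in the coupling.

Key step: step 17

Remark: locants C1–C20 are those of the target chain (C1 ester carbon, C8–C12 ring); the C12 trimethylsilyl ether is assumed to survive step 18 (if it were lost there, step 19 run without DMAP would give the target directly); epoxide 19 is drawn as the isomer expected from attack syn to the hydroxyl, and either isomer gives 21.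

**Fragment A**

Step 1
Reactants: 1 dibenzyl L-tartrate [dibenzyl (2R,3R)-2,3-dihydroxybutanedioate]
Product: 2 dibenzyl (4R,5R)-2,2-dimethyl-1,3-dioxolane-4,5-dicarboxylate
Conditions: 2-methoxypropene, CSA (cat.), CH2Cl2, 0 °C → rt
Reagents that add atoms: 2-methoxypropene, COC(C)=C
Why: Acid-catalysed acetalisation of a 1,2-diol with an enol ether, which touches neither stereocenter and ties the two oxygens into the trans-dioxolane that later steers both radical couplings.

Step 2
Reactants: 2 dibenzyl (4R,5R)-2,2-dimethyl-1,3-dioxolane-4,5-dicarboxylate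
Product: 3 (4R,5R)-5-[(benzyloxy)carbonyl]-2,2-dimethyl-1,3-dioxolane-4-carboxylic acid
Conditions: LiOH·H2O (1.0 equiv), THF/H2O, 0 °C; then 1 M HCl
Reagents that add atoms: lithium hydroxide, [Li+].[OH-]
Why: Mono-saponification of a C2-symmetric diester, in which the first carboxylate slows hydrolysis of the second ester by charge repulsion, so one equivalent of hydroxide should stop at the half ester.

Step 3
Reactants: 3 (4R,5R)-5-[(benzyloxy)carbonyl]-2,2-dimethyl-1,3-dioxolane-4-carboxylic acid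
Product: 4 4-benzyl 5-(1,3-dioxoisoindolin-2-yl) (4R,5R)-2,2-dimethyl-1,3-dioxolane-4,5-dicarboxylate
Conditions: N-hydroxyphthalimide, DIC, DMAP (cat.), CH2Cl2, rt
Reagents that add atoms: N-hydroxyphthalimide, ON1C(=O)c2ccccc2C1=O
Why: Steglich-type carbodiimide esterification gives the redox-active ester without touching the benzyl ester or the stereocenters.

Step 4
Reactants: 5 monomethyl glutarate (5-methoxy-5-oxopentanoic acid)
Product: 6 methyl 5-[(1,3-dioxoisoindolin-2-yl)oxy]-5-oxopentanoate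
Conditions: N-hydroxyphthalimide, DIC, DMAP (cat.), CH2Cl2, rt
Reagents that add atoms: N-hydroxyphthalimide, ON1C(=O)c2ccccc2C1=O
Why: The same Steglich-type esterification; the methyl ester is inert.

Step 5
Reactants: 4 4-benzyl 5-(1,3-dioxoisoindolin-2-yl) (4R,5R)-2,2-dimethyl-1,3-dioxolane-4,5-dicarboxylate; 6 methyl 5-[(1,3-dioxoisoindolin-2-yl)oxy]-5-oxopentanoate (3 equiv)
Product: 9 benzyl (4R,5S)-5-(4-methoxy-4-oxobutyl)-2,2-dimethyl-1,3-dioxolane-4-carboxylate, via dioxolan-4-yl radical 7 (not isolated), via 4-methoxy-4-oxobutyl radical 8 (not isolated)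
Conditions: NiCl2·6H2O (20 mol %), 2,2':6',2''-terpyridine (20 mol %), AgNO3 (30 mol %), NMP, Mg anode / RVC cathode, constant current, rt
Reagents that add atoms: none
Why: Ni-electrocatalytic doubly decarboxylative C(sp3)–C(sp3) cross-coupling of two redox-active esters, in which the flat radical 7 is joined to the primary radical 8 at nickel on the face anti to the neighbouring benzyl ester, so the new C5 centre (S) is set trans on the dioxolane.

Step 6
Reactants: 9 benzyl (4R,5S)-5-(4-methoxy-4-oxobutyl)-2,2-dimethyl-1,3-dioxolane-4-carboxylate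
Product: 10 (4R,5S)-5-(4-methoxy-4-oxobutyl)-2,2-dimethyl-1,3-dioxolane-4-carboxylic acid
Conditions: H2 (1 atm), Pd/C, EtOAc, rt
Reagents that add atoms: none
Why: Hydrogenolysis of the benzyl ester over Pd/C, which leaves the methyl ester and the acetonide untouched.

Step 7
Reactants: 10 (4R,5S)-5-(4-methoxy-4-oxobutyl)-2,2-dimethyl-1,3-dioxolane-4-carboxylic acid
Product: 11 1,3-dioxoisoindolin-2-yl (4R,5S)-5-(4-methoxy-4-oxobutyl)-2,2-dimethyl-1,3-dioxolane-4-carboxylate
Conditions: N-hydroxyphthalimide, DIC, DMAP (cat.), CH2Cl2, rt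
Reagents that add atoms: N-hydroxyphthalimide, ON1C(=O)c2ccccc2C1=O
Why: Steglich-type esterification to the redox-active ester that will release the C6 radical.

**Fragment B**

Step 8
Reactants: 12 (Z)-oct-2-en-1-ol
Product: 13 (Z)-1-chlorooct-2-ene
Conditions: NCS, Me2S, CH2Cl2, −20 → 0 °C
Reagents that add atoms: N-chlorosuccinimide, O=C1CCC(=O)N1Cl
Why: Corey–Kim-type chlorination of a primary allylic alcohol (alkoxysulfonium salt displaced by chloride in SN2 fashion), which keeps the Z alkene and gives no allylic transposition.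

Step 9
Reactants: 13 (Z)-1-chlorooct-2-ene; 14 (R)-4-[(tert-butyldimethylsilyl)oxy]cyclopent-2-en-1-one
Product: 16 (1S,4R)-4-[(tert-butyldimethylsilyl)oxy]-1-[(2Z)-oct-2-en-1-yl]cyclopent-2-en-1-ol, via (Z)-oct-2-enylbarium chloride 15 (not isolated)
Conditions: BaI2, lithium biphenylide (2 equiv), THF, rt; 13, −78 °C; then 14, −78 °C
Reagents that add atoms: none
Why: α-Selective, geometry-retaining allylbarium 1,2-addition to the enone carbonyl, with attack anti to the C4 silyloxy group setting the tertiary carbinol (the later C12).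

Step 10
Reactants: 16 (1S,4R)-4-[(tert-butyldimethylsilyl)oxy]-1-[(2Z)-oct-2-en-1-yl]cyclopent-2-en-1-ol
Product: 17 (1S,4R)-1-[(2Z)-oct-2-en-1-yl]cyclopent-2-ene-1,4-diol
Conditions: TBAF, THF, 0 °C → rt
Reagents that add atoms: none
Why: Fluoride-induced cleavage of the secondary silyl ether.

Step 11
Reactants: 17 (1S,4R)-1-[(2Z)-oct-2-en-1-yl]cyclopent-2-ene-1,4-diol
Product: 18 (4S)-4-hydroxy-4-[(2Z)-oct-2-en-1-yl]cyclopent-2-en-1-one
Conditions: MnO2 (activated), CH2Cl2, rt
Reagents that add atoms: none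
Why: MnO2 oxidation of the secondary allylic alcohol to the enone, which cannot touch the tertiary alcohol and removes the relay stereocenter once it has done its work.

Step 12
Reactants: 18 (4S)-4-hydroxy-4-[(2Z)-oct-2-en-1-yl]cyclopent-2-en-1-one
Product: 19 (1S,4S,5R)-4-hydroxy-4-[(2Z)-oct-2-en-1-yl]-6-oxabicyclo[3.1.0]hexan-2-one
Conditions: H2O2 (30 % aq.), NaOH (cat.), MeOH, 0 °C
Reagents that add atoms: hydrogen peroxide, OO
Why: Weitz–Scheffer nucleophilic epoxidation, selective for the electron-poor enone over the isolated Z alkene; hydroperoxide attack anti to the octenyl chain should give the epoxide syn to the hydroxyl.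

Step 13
Reactants: 19 (1S,4S,5R)-4-hydroxy-4-[(2Z)-oct-2-en-1-yl]-6-oxabicyclo[3.1.0]hexan-2-one
Product: 21 (4S)-2-chloro-4-hydroxy-4-[(2Z)-oct-2-en-1-yl]cyclopent-2-en-1-one, via chlorohydrin 20 (not isolated)
Conditions: conc. aq. HCl (3 equiv), THF, 0 °C → rt
Reagents that add atoms: hydrogen chloride, Cl
Why: Acid-mediated opening of the α,β-epoxy ketone by chloride at the α-carbon (the β-carbon is neopentyl-like) and dehydration of the resulting β-hydroxy ketone, the classical conversion of an enone epoxide into a 2-chloroenone.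

Step 14
Reactants: 21 (4S)-2-chloro-4-hydroxy-4-[(2Z)-oct-2-en-1-yl]cyclopent-2-en-1-one
Product: 22 (4S)-2-chloro-4-[(2Z)-oct-2-en-1-yl]-4-[(trimethylsilyl)oxy]cyclopent-2-en-1-one
Conditions: 1-(trimethylsilyl)imidazole, CH2Cl2, rt
Reagents that add atoms: 1-(trimethylsilyl)imidazole, C[Si](C)(C)n1ccnc1
Why: Silylation of the tertiary alcohol with a silylimidazole under neutral conditions, so the enone is not enolised.

Step 15
Reactants: 22 (4S)-2-chloro-4-[(2Z)-oct-2-en-1-yl]-4-[(trimethylsilyl)oxy]cyclopent-2-en-1-one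
Product: 24 (4R,5Z)-2-chloro-5-(hydroxymethylidene)-4-[(2Z)-oct-2-en-1-yl]-4-[(trimethylsilyl)oxy]cyclopent-2-en-1-one, via lithium enolate 23 (not isolated)
Conditions: LDA (1.1 equiv), THF, −78 °C; CF3CH2OCHO, −78 °C; AcOH quench
Reagents that add atoms: 2,2,2-trifluoroethyl formate, O=COCC(F)(F)F
Why: Crossed Claisen formylation of the kinetic lithium enolate with an activated formate; C5 of the ring is the only enolisable position, loss of the silyloxy group from 23 would need an antiaromatic cyclopentadienone, and the product should rest as the hydrogen-bonded Z enol.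

Step 16
Reactants: 24 (4R,5Z)-2-chloro-5-(hydroxymethylidene)-4-[(2Z)-oct-2-en-1-yl]-4-[(trimethylsilyl)oxy]cyclopent-2-en-1-one
Product: 26 [(Z)-[(2R)-4-chloro-2-[(2Z)-oct-2-en-1-yl]-5-oxo-2-[(trimethylsilyl)oxy]cyclopent-3-en-1-ylidene]methyl] trifluoromethanesulfonate, via lithium chelate 25 (not isolated)
Conditions: LiHMDS (1.05 equiv), THF, −78 °C; N-(5-chloropyridin-2-yl)bis(trifluoromethanesulfonyl)imide, −78 → −20 °C; aq. NH4Cl
Reagents that add atoms: N-(5-chloropyridin-2-yl)-1,1,1-trifluoro-N-[(trifluoromethyl)sulfonyl]methanesulfonamide, FC(F)(F)S(=O)(=O)N(c1ccc(Cl)cn1)S(=O)(=O)C(F)(F)F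
Why: Chelation-controlled enol triflation of a 1,3-dicarbonyl lithium enolate: the O–Li–O chelate 25 holds the aldehyde-derived oxygen cis to the ring carbonyl and this less hindered oxygen is sulfonylated, which should give the Z triflate.

**Union and end game**

Step 17
Reactants: 11 1,3-dioxoisoindolin-2-yl (4R,5S)-5-(4-methoxy-4-oxobutyl)-2,2-dimethyl-1,3-dioxolane-4-carboxylate (2 equiv); 26 [(Z)-[(2R)-4-chloro-2-[(2Z)-oct-2-en-1-yl]-5-oxo-2-[(trimethylsilyl)oxy]cyclopent-3-en-1-ylidene]methyl] trifluoromethanesulfonate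
Product: 28 methyl 4-[(4S,5S)-5-[(Z)-[(2R)-4-chloro-2-[(2Z)-oct-2-en-1-yl]-5-oxo-2-[(trimethylsilyl)oxy]cyclopent-3-en-1-ylidene]methyl]-2,2-dimethyl-1,3-dioxolan-4-yl]butanoate, via dioxolan-4-yl radical 27 (not isolated)
Conditions: NiCl2·6H2O (20 mol %), 2,2'-bipyridine (20 mol %), AgNO3 (30 mol %), DMF, Mg anode / RVC cathode, constant current (about 2.5 F per mol of 26), rt
Reagents that add atoms: none
Why: Proposed new method: cathodically formed zerovalent nickel (bipyridine) should insert into the vinylic C–OTf bond of 26 with retention to give a Z-alkenylnickel species held as a five-membered chelate by the C9 carbonyl, while single-electron reduction of 11 releases phthalimide anion, CO2 and the flat radical 27, which is captured at nickel and leaves by reductive elimination from trivalent nickel to form C6–C7. The closest known reaction type is the Ni-electrocatalytic decarboxylative alkenylation of redox-active esters with alkenyl bromides and iodides, together with Ni-catalysed reductive couplings of enol triflates with alkyl electrophiles; what is new is the 2-acyl enol triflate as partner. No ring is closed. The new stereocenter C6 is set by the C5 side chain on the dioxolane, because bond formation at the flat radical occurs anti to it and gives the trans-dioxolane (5S,6S) whatever the configuration of C6 in 11. The step needs retention of the Z geometry (secured by the carbonyl chelate, which also makes Z the preferred form should the alkenylnickel species equilibrate), reaction at C–OTf before the vinylic C–Cl (the vinylogous acyl triflate is far more reactive in oxidative addition, and 26 is the limiting partner) and no Giese addition of 27 to C11 (shielded by the quaternary C12).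

Step 18
Reactants: 28 methyl 4-[(4S,5S)-5-[(Z)-[(2R)-4-chloro-2-[(2Z)-oct-2-en-1-yl]-5-oxo-2-[(trimethylsilyl)oxy]cyclopent-3-en-1-ylidene]methyl]-2,2-dimethyl-1,3-dioxolan-4-yl]butanoate
Product: 29 methyl (5S,6S,7Z)-7-[(2R)-4-chloro-2-[(2Z)-oct-2-en-1-yl]-5-oxo-2-[(trimethylsilyl)oxy]cyclopent-3-en-1-ylidene]-5,6-dihydroxyheptanoate
Conditions: Me2BBr (2–3 equiv), CH2Cl2, −78 °C; then sat. aq. NaHCO3/THF, 0 °C; used crude
Reagents that add atoms: none
Why: Low-temperature acetonide cleavage with a bromoborane (oxygen complexation, bromide opening, hydrolytic work-up), chosen because it avoids protic acid, under which a free C6 hydroxyl cis to the C9 carbonyl could cyclodehydrate to a furan; the hindered tertiary silyl ether and the methyl ester should survive at −78 °C.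

Step 19
Reactants: 29 methyl (5S,6S,7Z)-7-[(2R)-4-chloro-2-[(2Z)-oct-2-en-1-yl]-5-oxo-2-[(trimethylsilyl)oxy]cyclopent-3-en-1-ylidene]-5,6-dihydroxyheptanoate
Product: 30 methyl (5S,6S,7Z)-5,6-bis(acetyloxy)-7-[(2R)-4-chloro-2-[(2Z)-oct-2-en-1-yl]-5-oxo-2-[(trimethylsilyl)oxy]cyclopent-3-en-1-ylidene]heptanoate
Conditions: Ac2O, pyridine, DMAP (cat.), CH2Cl2, 0 °C
Reagents that add atoms: acetic anhydride, CC(=O)OC(C)=O
Why: DMAP-catalysed acetylation of the two secondary alcohols, run on the crude diol so that the free C6 hydroxyl is short-lived; C12 is still silylated and cannot be acylated.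

Step 20
Reactants: 30 methyl (5S,6S,7Z)-5,6-bis(acetyloxy)-7-[(2R)-4-chloro-2-[(2Z)-oct-2-en-1-yl]-5-oxo-2-[(trimethylsilyl)oxy]cyclopent-3-en-1-ylidene]heptanoate
Product: 31 7Z-punaglandin 4, methyl (5S,6S,7Z)-5,6-bis(acetyloxy)-7-[(2R)-4-chloro-2-hydroxy-2-[(2Z)-oct-2-en-1-yl]-5-oxocyclopent-3-en-1-ylidene]heptanoate
Conditions: AcOH/THF/H2O (3:1:1), rt
Reagents that add atoms: none
Why: Mild aqueous-acid hydrolysis of the tertiary trimethylsilyl ether, safe now that O6 is acylated, which should leave the acetates, the methyl ester and the dienone untouched.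

**Compound list**

1 | dibenzyl L-tartrate | O=C(OCc1ccccc1)[C@H](O)[C@@H](O)C(=O)OCc1ccccc1 | starting material
2 | dibenzyl (4R,5R)-2,2-dimethyl-1,3-dioxolane-4,5-dicarboxylate | O=C(OCc1ccccc1)[C@@H]1OC(C)(C)O[C@H]1C(=O)OCc1ccccc1 | intermediate
3 | (4R,5R)-5-[(benzyloxy)carbonyl]-2,2-dimethyl-1,3-dioxolane-4-carboxylic acid | OC(=O)[C@@H]1OC(C)(C)O[C@H]1C(=O)OCc1ccccc1 | intermediate
4 | 4-benzyl 5-(1,3-dioxoisoindolin-2-yl) (4R,5R)-2,2-dimethyl-1,3-dioxolane-4,5-dicarboxylate | O=C(ON1C(=O)c2ccccc2C1=O)[C@@H]1OC(C)(C)O[C@H]1C(=O)OCc1ccccc1 | intermediate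
5 | monomethyl glutarate | COC(=O)CCCC(O)=O | starting material
6 | methyl 5-[(1,3-dioxoisoindolin-2-yl)oxy]-5-oxopentanoate | COC(=O)CCCC(=O)ON1C(=O)c2ccccc2C1=O | intermediate
7 | (5R)-5-[(benzyloxy)carbonyl]-2,2-dimethyl-1,3-dioxolan-4-yl radical | [CH]1OC(C)(C)O[C@H]1C(=O)OCc1ccccc1 | intermediate
8 | 4-methoxy-4-oxobutyl radical | [CH2]CCC(=O)OC | intermediate
9 | benzyl (4R,5S)-5-(4-methoxy-4-oxobutyl)-2,2-dimethyl-1,3-dioxolane-4-carboxylate | COC(=O)CCC[C@@H]1OC(C)(C)O[C@H]1C(=O)OCc1ccccc1 | intermediate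
10 | (4R,5S)-5-(4-methoxy-4-oxobutyl)-2,2-dimethyl-1,3-dioxolane-4-carboxylic acid | COC(=O)CCC[C@@H]1OC(C)(C)O[C@H]1C(O)=O | intermediate
11 | 1,3-dioxoisoindolin-2-yl (4R,5S)-5-(4-methoxy-4-oxobutyl)-2,2-dimethyl-1,3-dioxolane-4-carboxylate | COC(=O)CCC[C@@H]1OC(C)(C)O[C@H]1C(=O)ON1C(=O)c2ccccc2C1=O | intermediate
12 | (Z)-oct-2-en-1-ol | CCCCC/C=C\CO | starting material
13 | (Z)-1-chlorooct-2-ene | CCCCC/C=C\CCl | intermediate
14 | (R)-4-[(tert-butyldimethylsilyl)oxy]cyclopent-2-en-1-one | O=C1C=C[C@H](O[Si](C)(C)C(C)(C)C)C1 | starting material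
15 | (Z)-oct-2-enylbarium chloride | CCCCC/C=C\C[Ba]Cl | intermediate
16 | (1S,4R)-4-[(tert-butyldimethylsilyl)oxy]-1-[(2Z)-oct-2-en-1-yl]cyclopent-2-en-1-ol | CCCCC/C=C\C[C@@]1(O)C=C[C@H](O[Si](C)(C)C(C)(C)C)C1 | intermediate
17 | (1S,4R)-1-[(2Z)-oct-2-en-1-yl]cyclopent-2-ene-1,4-diol | CCCCC/C=C\C[C@@]1(O)C=C[C@H](O)C1 | intermediate
18 | (4S)-4-hydroxy-4-[(2Z)-oct-2-en-1-yl]cyclopent-2-en-1-one | CCCCC/C=C\C[C@@]1(O)C=CC(=O)C1 | intermediate
19 | (1S,4S,5R)-4-hydroxy-4-[(2Z)-oct-2-en-1-yl]-6-oxabicyclo[3.1.0]hexan-2-one | CCCCC/C=C\C[C@@]1(O)[C@@H]2O[C@@H]2C(=O)C1 | intermediate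
20 | (2R,3S,4S)-2-chloro-3,4-dihydroxy-4-[(2Z)-oct-2-en-1-yl]cyclopentan-1-one (chlorohydrin) | CCCCC/C=C\C[C@@]1(O)[C@H](O)[C@@H](Cl)C(=O)C1 | intermediate
21 | (4S)-2-chloro-4-hydroxy-4-[(2Z)-oct-2-en-1-yl]cyclopent-2-en-1-one | CCCCC/C=C\C[C@@]1(O)C=C(Cl)C(=O)C1 | intermediate
22 | (4S)-2-chloro-4-[(2Z)-oct-2-en-1-yl]-4-[(trimethylsilyl)oxy]cyclopent-2-en-1-one | CCCCC/C=C\C[C@@]1(O[Si](C)(C)C)C=C(Cl)C(=O)C1 | intermediate
23 | lithium enolate of 22 (deprotonated at ring C5) | CCCCC/C=C\C[C@@]1(O[Si](C)(C)C)C=C(Cl)C(O[Li])=C1 | intermediate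
24 | (4R,5Z)-2-chloro-5-(hydroxymethylidene)-4-[(2Z)-oct-2-en-1-yl]-4-[(trimethylsilyl)oxy]cyclopent-2-en-1-one | CCCCC/C=C\C[C@@]1(O[Si](C)(C)C)C=C(Cl)C(=O)/C1=C\O | intermediate
25 | lithium chelate (Z enolate) of 24 | CCCCC/C=C\C[C@@]1(O[Si](C)(C)C)C=C(Cl)C(=O)/C1=C\O[Li] | intermediate
26 | [(Z)-[(2R)-4-chloro-2-[(2Z)-oct-2-en-1-yl]-5-oxo-2-[(trimethylsilyl)oxy]cyclopent-3-en-1-ylidene]methyl] trifluoromethanesulfonate | CCCCC/C=C\C[C@@]1(O[Si](C)(C)C)C=C(Cl)C(=O)/C1=C\OS(=O)(=O)C(F)(F)F | intermediate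
27 | (5S)-5-(4-methoxy-4-oxobutyl)-2,2-dimethyl-1,3-dioxolan-4-yl radical | COC(=O)CCC[C@@H]1OC(C)(C)O[CH]1 | intermediate
28 | methyl 4-[(4S,5S)-5-[(Z)-[(2R)-4-chloro-2-[(2Z)-oct-2-en-1-yl]-5-oxo-2-[(trimethylsilyl)oxy]cyclopent-3-en-1-ylidene]methyl]-2,2-dimethyl-1,3-dioxolan-4-yl]butanoate | CCCCC/C=C\C[C@@]1(O[Si](C)(C)C)C=C(Cl)C(=O)/C1=C\[C@@H]2OC(C)(C)O[C@H]2CCCC(=O)OC | intermediate
29 | methyl (5S,6S,7Z)-7-[(2R)-4-chloro-2-[(2Z)-oct-2-en-1-yl]-5-oxo-2-[(trimethylsilyl)oxy]cyclopent-3-en-1-ylidene]-5,6-dihydroxyheptanoate | CCCCC/C=C\C[C@@]1(O[Si](C)(C)C)C=C(Cl)C(=O)/C1=C\[C@H](O)[C@H](CCCC(=O)OC)O | intermediate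
30 | methyl (5S,6S,7Z)-5,6-bis(acetyloxy)-7-[(2R)-4-chloro-2-[(2Z)-oct-2-en-1-yl]-5-oxo-2-[(trimethylsilyl)oxy]cyclopent-3-en-1-ylidene]heptanoate | CCCCC/C=C\C[C@@]1(O[Si](C)(C)C)C=C(Cl)C(=O)/C1=C\[C@H](OC(C)=O)[C@H](CCCC(=O)OC)OC(C)=O | intermediate
31 | 7Z-punaglandin 4 | CCCCC/C=C\C[C@@]1(O)C=C(Cl)C(=O)/C1=C\[C@H](OC(C)=O)[C@H](CCCC(=O)OC)OC(C)=O | target

**Count and risks**

Total step count: 20. Longest linear sequence: 13 steps (steps 8–20, from (Z)-oct-2-en-1-ol and 14).

Steps most likely to fail: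

1. Step 17 (Proposed new method). The enol triflate may be consumed by reductive cleavage, or nickel may insert into the vinylic C–Cl bond, before the radical is captured. The Z geometry may also erode if the radical adds directly to C7 and triflate is then lost, instead of passing through nickel. The fallback uses known chemistry and forms the C7–C8 bond instead; it sets out from 10 and 22 and comes back at 28. Acid 10 is reduced chemoselectively (BH3·SMe2, THF, 0 °C) to methyl 4-[(4S,5S)-5-(hydroxymethyl)-2,2-dimethyl-1,3-dioxolan-4-yl]butanoate F1, which is oxidised with Dess–Martin periodinane to methyl 4-[(4S,5R)-5-formyl-2,2-dimethyl-1,3-dioxolan-4-yl]butanoate F2. In this aldehyde the tartrate-derived C6 centre is kept, not reset, and the formyl carbon becomes C7. Aldol addition of lithium enolate 23 (from 22, LDA, −78 °C) to F2 should give the β-hydroxy ketone aldol adduct F3. This is converted into its mesylate F4 (MsCl, Et3N) and eliminated with DBU to give 28 together with the 7E isomer of 28 F5. The two are separated by chromatography, and F5 can be recycled by sensitised photoisomerisation.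

2. Step 16. Sulfonylation through a non-chelated enolate would give E/Z mixtures, sulfonylation may occur at the ketone oxygen, and the very electrophilic product may hydrolyse on work-up. The fallback sets the geometry after the coupling instead of before it; it sets out from 24 and comes back at 28. Triflation under non-chelating conditions (Tf2O, 2,6-di-tert-butyl-4-methylpyridine, CH2Cl2, −78 °C) should give the E enol triflate F6. Coupling of F6 with 11 under the conditions of step 17 should give the 7E isomer of 28 F5. Sensitised E/Z photoisomerisation of this cross-conjugated alkylidenecyclopentenone, with chromatographic recycling, then supplies 28.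

3. Step 18. Bromide, assisted by the boron Lewis acid, may add to C7 and leave again, scrambling the 7Z geometry. The silyl ether may be lost, and the freed Z-γ-hydroxy enone may cyclodehydrate to a furan during work-up. The fallback masks the C9 carbonyl while the diol is unveiled; it sets out from 28 and comes back at 31.
   - Luche reduction (NaBH4, CeCl3·7H2O, MeOH, −78 °C) should give the C9 carbinol of 28 F7 (both C9 epimers, which converge later).
   - Silylation (TIPSOTf, 2,6-lutidine) gives the C9 triisopropylsilyl ether F8.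
   - CSA in MeOH removes the acetonide and the trimethylsilyl group to give the C5,C6,C12-triol F9; no carbonyl is present to trap O6.
   - Ac2O/pyridine gives the 5,6-diacetate F10.
   - HF·pyridine gives the C9 alcohol diacetate F11.
   - Dess–Martin oxidation of this doubly allylic alcohol gives 31.

Further compounds
F1 | step 17 | methyl 4-[(4S,5S)-5-(hydroxymethyl)-2,2-dimethyl-1,3-dioxolan-4-yl]butanoate | COC(=O)CCC[C@@H]1OC(C)(C)O[C@H]1CO
F2 | step 17 | methyl 4-[(4S,5R)-5-formyl-2,2-dimethyl-1,3-dioxolan-4-yl]butanoate | COC(=O)CCC[C@@H]1OC(C)(C)O[C@H]1C=O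
F3 | step 17 | aldol adduct of 23 and F2 (β-hydroxy ketone, mixture at C7 and C8) | CCCCC/C=C\C[C@@]1(O[Si](C)(C)C)C=C(Cl)C(=O)C1C(O)[C@@H]2OC(C)(C)O[C@H]2CCCC(=O)OC
F4 | step 17 | C7 mesylate of F3 | CCCCC/C=C\C[C@@]1(O[Si](C)(C)C)C=C(Cl)C(=O)C1C(OS(C)(=O)=O)[C@@H]2OC(C)(C)O[C@H]2CCCC(=O)OC
F5 | step 17 | 7E isomer of 28 | CCCCC/C=C\C[C@@]1(O[Si](C)(C)C)C=C(Cl)C(=O)/C1=C/[C@@H]2OC(C)(C)O[C@H]2CCCC(=O)OC
F6 | step 16 | E enol triflate (geometric isomer of 26) | CCCCC/C=C\C[C@@]1(O[Si](C)(C)C)C=C(Cl)C(=O)/C1=C/OS(=O)(=O)C(F)(F)F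
F7 | step 18 | C9 carbinol of 28 (both C9 epimers, C6 cis to C9) | CCCCC/C=C\C[C@@]1(O[Si](C)(C)C)C=C(Cl)C(O)/C1=C\[C@@H]2OC(C)(C)O[C@H]2CCCC(=O)OC
F8 | step 18 | C9 triisopropylsilyl ether of F7 | CCCCC/C=C\C[C@@]1(O[Si](C)(C)C)C=C(Cl)C(O[Si](C(C)C)(C(C)C)C(C)C)/C1=C\[C@@H]2OC(C)(C)O[C@H]2CCCC(=O)OC
F9 | step 18 | C5,C6,C12-triol with C9 triisopropylsilyl ether | CCCCC/C=C\C[C@@]1(O)C=C(Cl)C(O[Si](C(C)C)(C(C)C)C(C)C)/C1=C\[C@H](O)[C@H](CCCC(=O)OC)O
F10 | step 18 | 5,6-diacetate with C9 triisopropylsilyl ether | CCCCC/C=C\C[C@@]1(O)C=C(Cl)C(O[Si](C(C)C)(C(C)C)C(C)C)/C1=C\[C@H](OC(C)=O)[C@H](CCCC(=O)OC)OC(C)=O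
F11 | step 18 | 5,6-diacetate with free C9 alcohol (9-dihydro form of 31) | CCCCC/C=C\C[C@@]1(O)C=C(Cl)C(O)/C1=C\[C@H](OC(C)=O)[C@H](CCCC(=O)OC)OC(C)=O
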